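Readings and results were generated by integration for an exercise, and the scatter is random.

The ratio of two half-lives shaped my reckoning for the south flask: how fast E stopped arriving against how fast it went.

common to all: Q 21 mM (held)
- south: D 0.10 M; the very flask that is asked about, followed so far
- south-west: D 0.067 M; run made earlier
- flask: D 0.10 M; time 10 h

| run | time / h | E / % |
|---|---|---|
| south | 0.667 | 9.6 |
| south | 1.00 | 11.7 |
| south | 2.00 | 16.9 |
| south | 4.00 | 13.7 |
| south-west | 0.667 | 10.3 |
| south-west | 1.33 | 14.8 |
| south-west | 3.00 | 20.5 |
| south-west | 8.00 | 9.4 |

(standard deviation of a reading: 1 percentage point)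

* the moment within 10 h at which there is most E
* the amount of E, in percent of the D charged, at that time
* the first time at which E reaches 7.7%, in the same percent

- at the start none of Q is in solution

In the south-west run E fell from 20.5% to 9.4% between 3.00 h and 8.00 h. With Q held I took that tail as pseudo-first-order, which gave 4.44 h, the time in which E halves: its fall half-life.

I then worked with the fraction left. Running the 4.00 h reading of the south run back to 1.00 h along that fall gave 21.9%, where E would have stood with nothing still to arrive. It stood at 11.7%, so 46.5% of that was still to come, a rise half-life of 0.905 h.

The ratio of the two was 4.91. The rise half-life belongs to the gap under the falling line, so I took E as that line times the filled fraction, and the top of this curve put my peak for the south flask at 2.32 h, a reading with all the scatter of its inputs.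

The forecast, which saw something that “rises and falls like a consecutive sequence”, gave a slightly later peak: 2.4 h, 17%, and 0.5 h for the level.

The south flask gave 2.36 h, 15.4% and 0.532 h, and the forecast held on all three.

    D + L → E (k = 0.320 L mol⁻¹ min⁻¹)
    L + E → X (k = 0.200 L mol⁻¹ min⁻¹)
    L + X → G (k = 0.00570 L mol⁻¹ min⁻¹)
    Q ⇌ L, rate k4*(csat - [L]) (kL = 0.110 min⁻¹)
    2 D → Z (k = 0.180 L mol⁻¹ min⁻¹)

In the south flask, each step taken net, E was made 2.33 times as fast as it was used at 1.29 h, but at 10.0 h that ratio stood at 0.116. Over the 7.64 h from peak to end, the fall half-life leaves 30.4%, which is 4.68% of the D charged, and the south flask held 4.40%. The neighbour charged with 0.025 M of D peaked at 29.4%; the same fraction of that is 8.94%, and it held 9.56% at 10.0 h.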